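**Plan**

1. Numbering used below: hydroazulene C1–C10 with C1/C5 the trans ring fusion; C3, C6, C9 are the carbinols; C4 and C10 carry =CH2; C7 carries C11(Me)–C12(OAc)–C13H2–C14H=C15Me2.
2. Retrosynthesis: remove the silyl ethers, cut C9–C10 (seven-membered ring, Nozaki–Hiyama–Kishi), return C3–OH to the ketone, cut C1–C5 (cyclopentane, Nazarov), then C1=C2 (aldol condensation), C4=C5 (Horner–Wadsworth–Emmons), C12–C13 (allylboration) and C7–C11 (Ireland–Claisen).
3. Enabling feature: in the five-membered ring, C3(OH)–C4(=CH2) sits next to the two vicinal, trans ring-fusion CH groups C5 and C1. This is the retron of a 2-methylenecyclopentanone formed by 4π closure of a cross-conjugated dienone between its two β-carbons (like polarity), with the cation ended by a CH2–Si group on C4. O6 and that silicon are tied in a temporary six-membered siloxane.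
4. Forward: open-chain C5–C9/C11–C15 piece, then siloxane enone, then dienone, then the cyclopentane (step 18), then the cycloheptane (step 23).
5. Stereochemistry: C6 from (S)-glyceraldehyde acetonide; C7 and C11 by Ireland–Claisen rearrangement; C12 by Brown allylboration; C5 and C1 by the siloxane-controlled conrotation; C3 by CBS reduction; C9 in the chromium-mediated closure.

Key step: step 18

Remark: (4S)-2,2-dimethyl-1,3-dioxolane-4-carbaldehyde, 2-bromoprop-2-enal and (−)-B-allyldiisopinocampheylborane (as a pentane solution) are taken as purchasable.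

**Route**

Step 1
Reactants: 1 (4S)-2,2-dimethyl-1,3-dioxolane-4-carbaldehyde; 2 methyl (triphenyl-λ5-phosphanylidene)acetate
Product: 3 methyl (2Z)-3-[(4R)-2,2-dimethyl-1,3-dioxolan-4-yl]prop-2-enoate
Conditions: MeOH, 0 °C
Reagents that add atoms: none
Why: Wittig reaction of a stabilised ylide, which in methanol gives mainly the Z-enoate from α-alkoxy aldehydes and leaves the dioxolane stereocentre (later C6) untouched.

Step 2
Reactants: 3 methyl (2Z)-3-[(4R)-2,2-dimethyl-1,3-dioxolan-4-yl]prop-2-enoate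
Product: 4 (2Z)-3-[(4R)-2,2-dimethyl-1,3-dioxolan-4-yl]prop-2-en-1-ol
Conditions: iBu2AlH (2.2 equiv), CH2Cl2, −78 °C
Reagents that add atoms: none
Why: reduction of the ester to the allylic alcohol with a dialkylaluminium hydride at low temperature leaves the Z-double bond and the acetal intact.

Step 3
Reactants: 4 (2Z)-3-[(4R)-2,2-dimethyl-1,3-dioxolan-4-yl]prop-2-en-1-ol; 5 propanoyl chloride
Product: 6 (2Z)-3-[(4R)-2,2-dimethyl-1,3-dioxolan-4-yl]prop-2-en-1-yl propanoate
Conditions: pyridine, DMAP (cat.), CH2Cl2, 0 °C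
Reagents that add atoms: none
Why: pyridine-mediated O-acylation of a primary allylic alcohol.

Step 4
Reactants: 6 (2Z)-3-[(4R)-2,2-dimethyl-1,3-dioxolan-4-yl]prop-2-en-1-yl propanoate
Product: 10 methyl (2S,3S)-3-[(4R)-2,2-dimethyl-1,3-dioxolan-4-yl]-2-methylpent-4-enoate, via (Z)-silyl ketene acetal 7 (not isolated), via trimethylsilyl ester 8 (not isolated), via carboxylic acid 9 (not isolated)
Conditions: LiN(iPr)2, THF/DMPU (4:1), −78 °C; Me3SiCl, −78 °C → rt; 1 M HCl; then Me3SiCHN2, MeOH/toluene, 0 °C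
Reagents that add atoms: trimethylsilyldiazomethane, C[Si](C)(C)C=[N+]=[N-]
Why: Ireland–Claisen rearrangement, in which enolisation in the presence of DMPU gives the Z(O)-enolate and hence ketene acetal 7, which rearranges through a chair with the new C7–C11 bond anti to the dioxolane C–O bond of the A(1,3)-locked Z-allyl unit, so that C6 sets C7 and the two double-bond geometries set the anti C7/C11 relationship; the acid is then methylated.

Step 5
Reactants: 10 methyl (2S,3S)-3-[(4R)-2,2-dimethyl-1,3-dioxolan-4-yl]-2-methylpent-4-enoate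
Product: 12 methyl (2S,3S)-3-[(4R)-2,2-dimethyl-1,3-dioxolan-4-yl]-5-hydroxy-2-methylpentanoate, via B-alkyl-9-borabicyclononane 11 (not isolated)
Conditions: 9-BBN, THF, 0 °C → rt; then 30% H2O2, aq. NaOAc, 0 °C
Reagents that add atoms: hydrogen peroxide, OO
Why: hydroboration–oxidation, in which 9-BBN adds anti-Markovnikov to the only alkene and buffered oxidation spares the ester.

Step 6
Reactants: 12 methyl (2S,3S)-3-[(4R)-2,2-dimethyl-1,3-dioxolan-4-yl]-5-hydroxy-2-methylpentanoate
Product: 13 methyl (2S,3S)-5-[tert-butyl(dimethyl)silyl]oxy-3-[(4R)-2,2-dimethyl-1,3-dioxolan-4-yl]-2-methylpentanoate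
Conditions: imidazole, DMF, 0 °C → rt
Reagents that add atoms: tert-butyldimethylsilyl chloride, CC(C)(C)[Si](C)(C)Cl
Why: silylation of the primary alcohol, done at once to forestall lactonisation onto the methyl ester.

Step 7
Reactants: 13 methyl (2S,3S)-5-[tert-butyl(dimethyl)silyl]oxy-3-[(4R)-2,2-dimethyl-1,3-dioxolan-4-yl]-2-methylpentanoate
Product: 14 (2S,3S)-5-[tert-butyl(dimethyl)silyl]oxy-3-[(4R)-2,2-dimethyl-1,3-dioxolan-4-yl]-2-methylpentanal
Conditions: iBu2AlH (1.1 equiv), CH2Cl2, −78 °C; Rochelle salt work-up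
Reagents that add atoms: none
Why: partial reduction of the ester stops at the tetrahedral aluminium hemiacetal at −78 °C, and the α-stereocentre (C11) is kept by using the aldehyde crude.

Step 8
Reactants: 14 (2S,3S)-5-[tert-butyl(dimethyl)silyl]oxy-3-[(4R)-2,2-dimethyl-1,3-dioxolan-4-yl]-2-methylpentanal; 15 (−)-B-allyldiisopinocampheylborane
Product: 16 (4S,5S,6S)-8-[tert-butyl(dimethyl)silyl]oxy-6-[(4R)-2,2-dimethyl-1,3-dioxolan-4-yl]-5-methyloct-1-en-4-ol
Conditions: Et2O, −78 °C; then 30% H2O2, pH 7 buffer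
Reagents that add atoms: none
Why: Brown allylboration through a closed chair transition state, in which the reagent from (+)-α-pinene attacks the Si face, which is also the Felkin–Anh face of the α-methyl aldehyde (matched pair), setting C12 as S.

Step 9
Reactants: 16 (4S,5S,6S)-8-[tert-butyl(dimethyl)silyl]oxy-6-[(4R)-2,2-dimethyl-1,3-dioxolan-4-yl]-5-methyloct-1-en-4-ol
Product: 17 (4S,5S,6S)-8-[tert-butyl(dimethyl)silyl]oxy-6-[(4R)-2,2-dimethyl-1,3-dioxolan-4-yl]-5-methyloct-1-en-4-yl acetate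
Conditions: DMAP (cat.), pyridine, CH2Cl2, rt
Reagents that add atoms: acetic anhydride, CC(=O)OC(C)=O
Why: DMAP-catalysed acetylation puts the C12 acetate of the target on the only free hydroxyl.

Step 10
Reactants: 17 (4S,5S,6S)-8-[tert-butyl(dimethyl)silyl]oxy-6-[(4R)-2,2-dimethyl-1,3-dioxolan-4-yl]-5-methyloct-1-en-4-yl acetate; 18 2-methylbut-2-ene
Product: 19 (5S,6S,7S)-9-[tert-butyl(dimethyl)silyl]oxy-7-[(4R)-2,2-dimethyl-1,3-dioxolan-4-yl]-2,6-dimethylnon-2-en-5-yl acetate
Conditions: second-generation Grubbs catalyst (H2IMes)(PCy3)Cl2Ru=CHPh (3 mol%), CH2Cl2, 18 as co-solvent, 40 °C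
Reagents that add atoms: none
Why: olefin cross-metathesis of the only terminal alkene with excess 2-methylbut-2-ene gives the trisubstituted prenyl end group with loss of propene.

Step 11
Reactants: 19 (5S,6S,7S)-9-[tert-butyl(dimethyl)silyl]oxy-7-[(4R)-2,2-dimethyl-1,3-dioxolan-4-yl]-2,6-dimethylnon-2-en-5-yl acetate
Product: 20 (5S,6S,7S)-9-[tert-butyl(dimethyl)silyl]oxy-7-[(1R)-1,2-dihydroxyethyl]-2,6-dimethylnon-2-en-5-yl acetate
Conditions: CuCl2·2H2O, MeCN, 0 °C
Reagents that add atoms: none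
Why: mild Lewis-acid hydrolysis of the terminal acetonide, to which the primary silyl ether and the acetate are stable at 0 °C.

Step 12
Reactants: 20 (5S,6S,7S)-9-[tert-butyl(dimethyl)silyl]oxy-7-[(1R)-1,2-dihydroxyethyl]-2,6-dimethylnon-2-en-5-yl acetate
Product: 21 bis(triethylsilyl) ether of 20
Conditions: imidazole, DMF, 0 °C
Reagents that add atoms: chlorotriethylsilane, CC[Si](CC)(CC)Cl
Why: silylation of both hydroxyls of the diol.

Step 13
Reactants: 21 bis(triethylsilyl) ether of 20
Product: 22 C5 aldehyde: (5S,6S,7S)-9-[tert-butyl(dimethyl)silyl]oxy-2,6-dimethyl-7-[(1R)-2-oxo-1-(triethylsilyloxy)ethyl]non-2-en-5-yl acetate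
Conditions: (COCl)2, DMSO, CH2Cl2, −78 °C; Et3N, −78 → −30 °C
Reagents that add atoms: none
Why: Swern oxidation applied directly to a primary triethylsilyl ether, which is cleaved and oxidised while the secondary triethylsilyl and the primary tert-butyldimethylsilyl ethers are inert.

Step 14
Reactants: 23 diethyl (2-oxopropyl)phosphonate; 24 (chloromethyl)dimethyl(propan-2-yloxy)silane
Product: 25 diethyl (1-{[dimethyl(propan-2-yloxy)silyl]methyl}-2-oxopropyl)phosphonate
Conditions: NaH, NaI (cat.), DMF, 0 → 60 °C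
Reagents that add atoms: none
Why: C-alkylation of the sodium enolate of a β-ketophosphonate by an α-halosilane (SN2, helped by silicon and by iodide catalysis).

Step 15
Reactants: 22 C5 aldehyde; 25 diethyl (1-{[dimethyl(propan-2-yloxy)silyl]methyl}-2-oxopropyl)phosphonate
Product: 26 open-chain methyl enone (acetyl carbon = C3; C4=C5 with C6 cis to the CH2SiMe2(OiPr) group on C4; 6R-OSiEt3, 7S, 9-OTBS, 11S, 12S-OAc)
Conditions: NaH, THF, 0 °C → rt
Reagents that add atoms: none
Why: Horner–Wadsworth–Emmons olefination, in which the α-branched β-ketophosphonate anion gives the trisubstituted enone with C6 trans to the acetyl group, the geometry needed for ring closure in step 16.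

Step 16
Reactants: 26 open-chain methyl enone
Product: 28 siloxane enone: 4-acetyl-2,2-dimethyl-3,6-dihydro-2H-1,2-oxasiline carrying at its C6 (R; = skeleton C6) the C7–C9/C11–C15 chain, via C6 alcohol 27 (not isolated)
Conditions: PPTS, MeOH/CH2Cl2 (1:4), 0 °C; concentrate; then PPTS, toluene, 4 Å MS, 45 °C
Reagents that add atoms: none
Why: acid methanolysis removes the secondary triethylsilyl ether much faster than the primary tert-butyldimethylsilyl ether, and the freed C6 hydroxyl then displaces isopropanol at silicon (transetherification), which only the isomer with C6 cis to CH2Si can do.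

Step 17
Reactants: 28 siloxane enone; 29 2-bromoprop-2-enal
Product: 32 siloxane dienone: cross-conjugated (1E)-dienone C5=C4–C3(=O)–C2=C1 with C10(Br)=CH2 on C1 and the siloxane ring intact, via aldol adduct 30 (not isolated), via mesylate 31 (not isolated)
Conditions: Bu2BOTf, iPr2NEt, CH2Cl2, −78 °C; 29, −78 → 0 °C; MeOH/pH 7 buffer; then MsCl, Et3N, CH2Cl2, 0 °C → rt
Reagents that add atoms: none
Why: boron-mediated aldol addition of the methyl ketone (soft enolisation does not touch the acetate) to the aldehyde, followed by mesylation and E1cB elimination, gives the E-enone.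

Step 18
Reactants: 32 siloxane dienone
Product: 34 (1R,5S)-2-methylenecyclopentanone: C3 ketone, C4=CH2, C5 carrying the C6(OH) chain, C1 carrying the 1-bromovinyl group, H-1/H-5 trans, via chlorodimethylsilyl ether 33 (not isolated)
Conditions: FeCl3 (1.1 equiv), CH2Cl2, −40 → 0 °C; then AcOH/THF/H2O, 0 °C
Reagents that add atoms: none
Why: Proposed new method: FeCl3 activates the dienone as a 3-oxidopentadienyl cation, whose two β-carbons (C5 and C1, both acceptor positions) are joined by thermal conrotatory 4π electrocyclisation (Nazarov reaction) to an oxyallyl cation; its C4 terminus is then β to the ring silicon, the Si–CH2 bond is lost to chloride (β-silicon effect) and the cation ends as the C4 exocyclic methylene next to the C3 ketone, both new stereocentres being kept. The closest known reaction type is the Nazarov cyclisation of open-chain α-(trimethylsilylmethyl) divinyl ketones to 2-methylenecyclopentanones; a silicon held in a 1-oxa-2-silacyclohex-4-ene has not been used in this role. The cyclopentane is closed in the 4π-conrotatory electrocyclic mode, and the temporary six-membered siloxane is opened in the same event. The trans relationship of C1 and C5 follows from conrotation of two termini that both carry their substituent outside (any Z-enone isomerises under the Lewis acid and converges on the same cation); the configuration of C5 is controlled by C6, because the siloxane ring holds the C6–O bond in the dienone plane and the C7 branch over one face, so that the new bond should form anti to it, as in additions to 4-substituted cyclohex-2-enones. The step needs torquoselectivity and silicon loss in preference to loss of H-5 or H-1: the first is secured by the ring-locked C6 centre, the second by the roughly 45° torsion of the ring Si–CH2 bond against the cationic p-orbital, which leaves good σ–p overlap.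

Step 19
Reactants: 34 (1R,5S)-2-methylenecyclopentanone
Product: 35 (1R,3S,5S)-diol: C3 and C6 hydroxyls free
Conditions: (R)-2-methyl-CBS-oxazaborolidine (0.5 equiv), catecholborane, toluene, −78 °C
Reagents that add atoms: none
Why: Corey–Bakshi–Shibata reduction, in which the (R)-catalyst binds the ketone with the 2-methylene (alkenyl) side as the large group and delivers hydride to give the (S)-carbinol at C3, the catalysed 1,2-reduction outrunning conjugate reduction at −78 °C.

Step 20
Reactants: 35 (1R,3S,5S)-diol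
Product: 36 tris(silyl) ether: C3, C6 and C9 oxygens all as tert-butyldimethylsilyl ethers
Conditions: 2,6-lutidine, CH2Cl2, −78 → 0 °C
Reagents that add atoms: tert-butyldimethylsilyl triflate, CC(C)(C)[Si](C)(C)OS(=O)(=O)C(F)(F)F
Why: silyl triflate silylation protects both secondary hydroxyls, the hindered C6–OH included.

Step 21
Reactants: 36 tris(silyl) ether
Product: 37 C9 primary alcohol (C3 and C6 silyl ethers kept)
Conditions: HF·pyridine, pyridine, THF, 0 °C
Reagents that add atoms: none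
Why: buffered HF·pyridine cleaves the primary silyl ether much faster than the two secondary ones.

Step 22
Reactants: 37 C9 primary alcohol
Product: 38 C9 aldehyde
Conditions: Dess–Martin periodinane, NaHCO3, CH2Cl2, 0 °C → rt
Reagents that add atoms: none
Why: buffered Dess–Martin oxidation gives the aldehyde without touching the alkenes, the vinyl bromide or the acetate.

Step 23
Reactants: 38 C9 aldehyde
Product: 39 bis(silyl) ether of the target: hydroazulene with free 9R-hydroxyl, C3 and C6 as tert-butyldimethylsilyl ethers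
Conditions: CrCl2 (6 equiv), NiCl2 (2 mol%), DMSO/THF, rt, 2 mM
Reagents that add atoms: none
Why: Nozaki–Hiyama–Kishi reaction, in which NiCl2-catalysed formation of the alkenylchromium reagent from the vinyl bromide and its addition to the aldehyde close the seven-membered ring and give the C9 allylic alcohol next to the C10 methylene directly; the C9–O bond is expected on the face of H-1, with the chromium-bound oxygen turned away from the cyclopentane.

Step 24
Reactants: 39 bis(silyl) ether of the target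
Product: 40 CNP0210891.3 (1R,3S,5S,6R,7S,9R,11S,12S)
Conditions: HF·pyridine, THF/MeCN, 0 °C → rt
Reagents that add atoms: none
Why: fluoride cleavage of both silyl ethers, to which the acetate and the two allylic alcohols are stable.

**Compound list**

1 | (4S)-2,2-dimethyl-1,3-dioxolane-4-carbaldehyde | O=C[C@@H]1COC(C)(C)O1 | starting material
2 | methyl (triphenyl-λ5-phosphanylidene)acetate | COC(=O)C=P(c1ccccc1)(c1ccccc1)c1ccccc1 | starting material
3 | methyl (2Z)-3-[(4R)-2,2-dimethyl-1,3-dioxolan-4-yl]prop-2-enoate | COC(=O)/C=C\[C@@H]1COC(C)(C)O1 | intermediate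
4 | (2Z)-3-[(4R)-2,2-dimethyl-1,3-dioxolan-4-yl]prop-2-en-1-ol | OC/C=C\[C@@H]1COC(C)(C)O1 | intermediate
5 | propanoyl chloride | CCC(=O)Cl | starting material
6 | (2Z)-3-[(4R)-2,2-dimethyl-1,3-dioxolan-4-yl]prop-2-en-1-yl propanoate | CCC(=O)OC/C=C\[C@@H]1COC(C)(C)O1 | intermediate
7 | (Z)-trimethylsilyl ketene acetal of 6 | C/C=C(\O[Si](C)(C)C)OC/C=C\[C@@H]1COC(C)(C)O1 | intermediate
8 | trimethylsilyl (2S,3S)-3-[(4R)-2,2-dimethyl-1,3-dioxolan-4-yl]-2-methylpent-4-enoate | C[Si](C)(C)OC(=O)[C@@H](C)[C@H](C=C)[C@@H]1COC(C)(C)O1 | intermediate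
9 | (2S,3S)-3-[(4R)-2,2-dimethyl-1,3-dioxolan-4-yl]-2-methylpent-4-enoic acid | OC(=O)[C@@H](C)[C@H](C=C)[C@@H]1COC(C)(C)O1 | intermediate
10 | methyl (2S,3S)-3-[(4R)-2,2-dimethyl-1,3-dioxolan-4-yl]-2-methylpent-4-enoate | COC(=O)[C@@H](C)[C@H](C=C)[C@@H]1COC(C)(C)O1 | intermediate
11 | B-alkyl-9-borabicyclo[3.3.1]nonane from 10 | COC(=O)[C@@H](C)[C@H](CCB1C2CCCC1CCC2)[C@@H]1COC(C)(C)O1 | intermediate
12 | methyl (2S,3S)-3-[(4R)-2,2-dimethyl-1,3-dioxolan-4-yl]-5-hydroxy-2-methylpentanoate | COC(=O)[C@@H](C)[C@H](CCO)[C@@H]1COC(C)(C)O1 | intermediate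
13 | methyl (2S,3S)-5-[tert-butyl(dimethyl)silyl]oxy-3-[(4R)-2,2-dimethyl-1,3-dioxolan-4-yl]-2-methylpentanoate | COC(=O)[C@@H](C)[C@H](CCO[Si](C)(C)C(C)(C)C)[C@@H]1COC(C)(C)O1 | intermediate
14 | (2S,3S)-5-[tert-butyl(dimethyl)silyl]oxy-3-[(4R)-2,2-dimethyl-1,3-dioxolan-4-yl]-2-methylpentanal | O=C[C@@H](C)[C@H](CCO[Si](C)(C)C(C)(C)C)[C@@H]1COC(C)(C)O1 | intermediate
15 | (−)-B-allyldiisopinocampheylborane, allylbis[(1R,2S,3R,5R)-2,6,6-trimethylbicyclo[3.1.1]heptan-3-yl]borane | C=CCB([C@@H]1C[C@@H]2C[C@H]([C@H]1C)C2(C)C)[C@@H]1C[C@@H]2C[C@H]([C@H]1C)C2(C)C | starting material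
16 | (4S,5S,6S)-8-[tert-butyl(dimethyl)silyl]oxy-6-[(4R)-2,2-dimethyl-1,3-dioxolan-4-yl]-5-methyloct-1-en-4-ol | C=CC[C@H](O)[C@@H](C)[C@H](CCO[Si](C)(C)C(C)(C)C)[C@@H]1COC(C)(C)O1 | intermediate
17 | (4S,5S,6S)-8-[tert-butyl(dimethyl)silyl]oxy-6-[(4R)-2,2-dimethyl-1,3-dioxolan-4-yl]-5-methyloct-1-en-4-yl acetate | C=CC[C@H](OC(C)=O)[C@@H](C)[C@H](CCO[Si](C)(C)C(C)(C)C)[C@@H]1COC(C)(C)O1 | intermediate
18 | 2-methylbut-2-ene | CC=C(C)C | starting material
19 | (5S,6S,7S)-9-[tert-butyl(dimethyl)silyl]oxy-7-[(4R)-2,2-dimethyl-1,3-dioxolan-4-yl]-2,6-dimethylnon-2-en-5-yl acetate | CC(C)=CC[C@H](OC(C)=O)[C@@H](C)[C@H](CCO[Si](C)(C)C(C)(C)C)[C@@H]1COC(C)(C)O1 | intermediate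
20 | (5S,6S,7S)-9-[tert-butyl(dimethyl)silyl]oxy-7-[(1R)-1,2-dihydroxyethyl]-2,6-dimethylnon-2-en-5-yl acetate | CC(C)=CC[C@H](OC(C)=O)[C@@H](C)[C@H](CCO[Si](C)(C)C(C)(C)C)[C@@H](O)CO | intermediate
21 | bis(triethylsilyl) ether of 20 | CC(C)=CC[C@H](OC(C)=O)[C@@H](C)[C@H](CCO[Si](C)(C)C(C)(C)C)[C@@H](O[Si](CC)(CC)CC)CO[Si](CC)(CC)CC | intermediate
22 | C5 aldehyde, (5S,6S,7S)-9-[tert-butyl(dimethyl)silyl]oxy-2,6-dimethyl-7-[(1R)-2-oxo-1-(triethylsilyloxy)ethyl]non-2-en-5-yl acetate | CC(C)=CC[C@H](OC(C)=O)[C@@H](C)[C@H](CCO[Si](C)(C)C(C)(C)C)[C@@H](O[Si](CC)(CC)CC)C=O | intermediate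
23 | diethyl (2-oxopropyl)phosphonate | CCOP(=O)(OCC)CC(C)=O | starting material
24 | (chloromethyl)dimethyl(propan-2-yloxy)silane | CC(C)O[Si](C)(C)CCl | starting material
25 | diethyl (1-{[dimethyl(propan-2-yloxy)silyl]methyl}-2-oxopropyl)phosphonate | CCOP(=O)(OCC)C(C[Si](C)(C)OC(C)C)C(C)=O | intermediate
26 | open-chain methyl enone (C4=C5, C6 cis to CH2Si; 6R-OSiEt3, 7S, 11S, 12S) | CC(=O)/C(C[Si](C)(C)OC(C)C)=C/[C@H](O[Si](CC)(CC)CC)[C@@H](CCO[Si](C)(C)C(C)(C)C)[C@H](C)[C@H](CC=C(C)C)OC(C)=O | intermediate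
27 | C6 alcohol of 26 | CC(=O)/C(C[Si](C)(C)OC(C)C)=C/[C@H](O)[C@@H](CCO[Si](C)(C)C(C)(C)C)[C@H](C)[C@H](CC=C(C)C)OC(C)=O | intermediate
28 | siloxane enone, 4-acetyl-2,2-dimethyl-3,6-dihydro-2H-1,2-oxasiline with the chain on its C6 (R) | CC(=O)C1=C[C@H](O[Si](C)(C)C1)[C@@H](CCO[Si](C)(C)C(C)(C)C)[C@H](C)[C@H](CC=C(C)C)OC(C)=O | intermediate
29 | 2-bromoprop-2-enal | C=C(Br)C=O | starting material
30 | aldol adduct of 28 and 29 (carbinol carbon unassigned) | C=C(Br)C(O)CC(=O)C1=C[C@H](O[Si](C)(C)C1)[C@@H](CCO[Si](C)(C)C(C)(C)C)[C@H](C)[C@H](CC=C(C)C)OC(C)=O | intermediate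
31 | mesylate of 30 | C=C(Br)C(OS(C)(=O)=O)CC(=O)C1=C[C@H](O[Si](C)(C)C1)[C@@H](CCO[Si](C)(C)C(C)(C)C)[C@H](C)[C@H](CC=C(C)C)OC(C)=O | intermediate
32 | siloxane dienone, (1E)-cross-conjugated dienone with 1-bromovinyl on C1 | C=C(Br)/C=C/C(=O)C1=C[C@H](O[Si](C)(C)C1)[C@@H](CCO[Si](C)(C)C(C)(C)C)[C@H](C)[C@H](CC=C(C)C)OC(C)=O | intermediate
33 | chlorodimethylsilyl ether of 34 | C=C1C(=O)C[C@@H](C(Br)=C)[C@@H]1[C@H](O[Si](C)(C)Cl)[C@@H](CCO[Si](C)(C)C(C)(C)C)[C@H](C)[C@H](CC=C(C)C)OC(C)=O | intermediate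
34 | (1R,5S)-2-methylenecyclopentanone with free C6 hydroxyl | C=C1C(=O)C[C@@H](C(Br)=C)[C@@H]1[C@H](O)[C@@H](CCO[Si](C)(C)C(C)(C)C)[C@H](C)[C@H](CC=C(C)C)OC(C)=O | intermediate
35 | (1R,3S,5S)-diol (C3 and C6 hydroxyls) | C=C1[C@@H](O)C[C@@H](C(Br)=C)[C@@H]1[C@H](O)[C@@H](CCO[Si](C)(C)C(C)(C)C)[C@H](C)[C@H](CC=C(C)C)OC(C)=O | intermediate
36 | tris(tert-butyldimethylsilyl) ether (O3, O6, O9) | C=C1[C@@H](O[Si](C)(C)C(C)(C)C)C[C@@H](C(Br)=C)[C@@H]1[C@H](O[Si](C)(C)C(C)(C)C)[C@@H](CCO[Si](C)(C)C(C)(C)C)[C@H](C)[C@H](CC=C(C)C)OC(C)=O | intermediate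
37 | C9 primary alcohol | C=C1[C@@H](O[Si](C)(C)C(C)(C)C)C[C@@H](C(Br)=C)[C@@H]1[C@H](O[Si](C)(C)C(C)(C)C)[C@@H](CCO)[C@H](C)[C@H](CC=C(C)C)OC(C)=O | intermediate
38 | C9 aldehyde | C=C1[C@@H](O[Si](C)(C)C(C)(C)C)C[C@@H](C(Br)=C)[C@@H]1[C@H](O[Si](C)(C)C(C)(C)C)[C@@H](CC=O)[C@H](C)[C@H](CC=C(C)C)OC(C)=O | intermediate
39 | 3,6-bis(tert-butyldimethylsilyl) ether of the target | C=C1[C@H]2[C@H](O[Si](C)(C)C(C)(C)C)[C@H]([C@H](C)[C@H](CC=C(C)C)OC(C)=O)C[C@@H](O)C(=C)[C@@H]2C[C@@H]1O[Si](C)(C)C(C)(C)C | intermediate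
40 | CNP0210891.3 | C=C1[C@H]2[C@H](O)[C@H]([C@H](C)[C@H](CC=C(C)C)OC(C)=O)C[C@@H](O)C(=C)[C@@H]2C[C@@H]1O | target

**Step count and risks**

Total step count: 24. Longest linear sequence: 23 steps (steps 1–13 and 15–24; step 14 makes the phosphonate separately).

Steps most likely to fail:

1. Step 18 (proposed new method). What may go wrong: the oxyallyl cation loses H-5 or H-1 instead of the ring silicon (endocyclic enone), or the siloxane opens at Si–O before cyclisation, so that torquoselectivity is lost. Fallback with the established open-chain substrate class: set out from 22. Alkylate 23 with (chloromethyl)trimethylsilane (NaH, NaI, DMF) to diethyl [2-oxo-1-(trimethylsilylmethyl)propyl]phosphonate F1. Horner–Wadsworth–Emmons reaction of F1 with 22 gives the open-chain trimethylsilylmethyl enone F2. Aldol condensation with 29 as in step 17 gives the open-chain dienone F3. FeCl3 in CH2Cl2 at −40 °C then performs the known Nazarov cyclisation of an α-(trimethylsilylmethyl) divinyl ketone, whose freely rotating CH2–SiMe3 bond aligns with the cation, to the 6-O-triethylsilyl methylenecyclopentanone F4. The C1/C5 trans pair is again fixed by conrotation, but facial control now rests only on the open-chain C6 centre, so the two trans diastereomers may have to be separated. PPTS in MeOH removes the triethylsilyl group and the route is rejoined at 34.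

2. Step 23. What may go wrong: poor facial selectivity in the addition of the alkenylchromium reagent to the aldehyde, giving a mixture at C9. Fallback that sets C9 by reagent-controlled reduction instead: set out from the crude cyclisation mixture obtained from 38. Oxidise it with Dess–Martin periodinane to the cross-conjugated C9 enone F5. Reduce F5 with (S)-2-methyl-CBS-oxazaborolidine and catecholborane at −78 °C (the alkenyl side again acts as the large group, giving 9R). The route is rejoined at 39.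

3. Step 4. What may go wrong: incomplete control of enolate geometry, which erodes the C7/C11 relationship. Fallback that sets the two centres in separate steps: set out from 4. Johnson orthoester Claisen rearrangement (triethyl orthoacetate, cat. propanoic acid, 140 °C; same chair and same facial control by C6) gives ethyl (3R)-3-[(4R)-2,2-dimethyl-1,3-dioxolan-4-yl]pent-4-enoate F6. LiOH gives the acid F7. Pivaloyl chloride/Et3N and lithiated (S)-4-benzyloxazolidin-2-one give the imide F8. Evans alkylation (NaN(SiMe3)2, MeI, −78 °C; methyl enters anti to the benzyl group) gives the α-methyl imide F9. NaOMe in MeOH at 0 °C releases the auxiliary and the route is rejoined at 10.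

**Further compounds**

F1 | step 18 | diethyl [2-oxo-1-(trimethylsilylmethyl)propyl]phosphonate | CCOP(=O)(OCC)C(C[Si](C)(C)C)C(C)=O
F2 | step 18 | open-chain trimethylsilylmethyl enone (C6 as triethylsilyl ether) | CC(=O)/C(C[Si](C)(C)C)=C/[C@H](O[Si](CC)(CC)CC)[C@@H](CCO[Si](C)(C)C(C)(C)C)[C@H](C)[C@H](CC=C(C)C)OC(C)=O
F3 | step 18 | open-chain dienone | C=C(Br)/C=C/C(=O)/C(C[Si](C)(C)C)=C/[C@H](O[Si](CC)(CC)CC)[C@@H](CCO[Si](C)(C)C(C)(C)C)[C@H](C)[C@H](CC=C(C)C)OC(C)=O
F4 | step 18 | 6-O-triethylsilyl ether of 34 | C=C1C(=O)C[C@@H](C(Br)=C)[C@@H]1[C@H](O[Si](CC)(CC)CC)[C@@H](CCO[Si](C)(C)C(C)(C)C)[C@H](C)[C@H](CC=C(C)C)OC(C)=O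
F5 | step 23 | C9 enone of 39 | C=C1[C@H]2[C@H](O[Si](C)(C)C(C)(C)C)[C@H]([C@H](C)[C@H](CC=C(C)C)OC(C)=O)CC(=O)C(=C)[C@@H]2C[C@@H]1O[Si](C)(C)C(C)(C)C
F6 | step 4 | ethyl (3R)-3-[(4R)-2,2-dimethyl-1,3-dioxolan-4-yl]pent-4-enoate | CCOC(=O)C[C@H](C=C)[C@@H]1COC(C)(C)O1
F7 | step 4 | (3R)-3-[(4R)-2,2-dimethyl-1,3-dioxolan-4-yl]pent-4-enoic acid | OC(=O)C[C@H](C=C)[C@@H]1COC(C)(C)O1
F8 | step 4 | (4S)-4-benzyl-3-{(3R)-3-[(4R)-2,2-dimethyl-1,3-dioxolan-4-yl]pent-4-enoyl}oxazolidin-2-one | O=C(C[C@H](C=C)[C@@H]1COC(C)(C)O1)N1[C@@H](Cc2ccccc2)COC1=O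
F9 | step 4 | (4S)-4-benzyl-3-{(2S,3S)-3-[(4R)-2,2-dimethyl-1,3-dioxolan-4-yl]-2-methylpent-4-enoyl}oxazolidin-2-one | O=C([C@@H](C)[C@H](C=C)[C@@H]1COC(C)(C)O1)N1[C@@H](Cc2ccccc2)COC1=O
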